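The cyclohexane ring C1–C6 is traced back to a cyclopentane through the α-ketol retron hidden in the vicinal tertiary/secondary diol C1(OH)–C6(OH). Once C6 is oxidised to C6=O, C1 can arise by a 1,2-shift. The precursor is a 1-(benzoyloxyacetyl)cyclopentanol whose carbinol carbon is the future C6 and whose ring neighbours are the future C2 (OTBS) and C5 (OBz). Under a chelating Lewis acid the C2–C6 bond moves to the side-chain carbonyl carbon. In one operation this inserts C1 into the ring (five to six), creates the fully substituted carbinol with its CH2OBz arm, and relays the configuration of the sacrificed carbinol to C1. Reduction at C6 and desilylation finish the synthesis.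

Key step: step 7

Numbering (target): C1 is the ring carbon bearing OH and CH2OBz (C7). C2 is the CH(OH) next to C3H2, followed by C4H2. C5 is CH(OBz), and C6 is the CH(OH) between C5 and C1.
Assumption: 2-bromocyclopent-2-en-1-one and 2-(benzoyloxy)acetic acid (the O-benzoate of glycolic acid) are taken as commercial.

Step 1
Reactants: 1 2-bromocyclopent-2-en-1-one
Product: 2 (1R)-2-bromocyclopent-2-en-1-ol
Conditions: (S)-Me-CBS (10 mol %), BH3·SMe2, THF, −10 °C; MeOH, aq. work-up
Reagents that add atoms: none
Why: Corey–Bakshi–Shibata reduction in which the bromoalkene arm acts as the large group, so the (S)-catalyst should deliver hydride to give the (R)-carbinol (future C2), while the electron-poor bromoalkene resists hydroboration.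

Step 2
Reactants: 2 (1R)-2-bromocyclopent-2-en-1-ol
Product: 3 {[(1R)-2-bromocyclopent-2-en-1-yl]oxy}(tert-butyl)dimethylsilane
Conditions: TBSCl, imidazole, DMF, rt
Reagents that add atoms: tert-butyldimethylsilyl chloride, CC(C)(C)[Si](C)(C)Cl
Why: Standard imidazole-promoted silylation of a secondary allylic alcohol, which leaves the stereocentre untouched and installs the bulky group that later shields one ring face.

Step 3
Reactants: 4 2-(benzoyloxy)acetic acid
Product: 5 2-(benzoyloxy)acetyl chloride
Conditions: (COCl)2, DMF (cat.), CH2Cl2, 0 °C → rt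
Reagents that add atoms: oxalyl chloride, O=C(Cl)C(=O)Cl
Why: Acid chloride formation through the catalytic chloroiminium (Vilsmeier-type) activation, which does not touch the benzoate.

Step 4
Reactants: 3 {[(1R)-2-bromocyclopent-2-en-1-yl]oxy}(tert-butyl)dimethylsilane; 5 2-(benzoyloxy)acetyl chloride
Product: 8 2-[(5R)-5-(tert-butyldimethylsilyloxy)cyclopent-1-en-1-yl]-2-oxoethyl benzoate, via alkenyllithium 6 (not isolated), via alkenylzinc chloride 7 (not isolated)
Conditions: t-BuLi (2.1 equiv), Et2O, −78 °C; ZnCl2 (THF), −78 → 0 °C; 5, Pd(PPh3)4 (5 mol %), THF, 0 °C → rt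
Reagents that add atoms: tert-butyllithium, [Li]C(C)(C)C (Li of 6); zinc chloride, Cl[Zn]Cl (ZnCl of 7)
Why: Bromine–lithium exchange, transmetalation and Negishi acylation, in which the mild alkenylzinc couples with the acid chloride at palladium and spares both the benzoate and the product ketone; β-elimination of the silyloxy group is excluded because it would give a five-membered cyclic allene.

Step 5
Reactants: 8 2-[(5R)-5-(tert-butyldimethylsilyloxy)cyclopent-1-en-1-yl]-2-oxoethyl benzoate
Product: 9 2-[(1R,2R,5R)-2-(tert-butyldimethylsilyloxy)-1,5-dihydroxycyclopentyl]-2-oxoethyl benzoate (1-OH and 5-OH cis to each other, both trans to 2-OTBS)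
Conditions: OsO4 (4 mol %), NMO, citric acid, t-BuOH/acetone/H2O, rt
Reagents that add atoms: N-methylmorpholine N-oxide, C[N+]1([O-])CCOCC1; water, O; both oxygens are handed over by the catalyst osmium tetroxide, O=[Os](=O)(=O)=O
Why: Catalytic osmium tetroxide syn-dihydroxylation (citric acid variant for electron-poor alkenes) on the ring face anti to the allylic OTBS group, which sets the tertiary carbinol and the future C5 in one suprafacial addition.

Step 6
Reactants: 9 2-[(1R,2R,5R)-2-(tert-butyldimethylsilyloxy)-1,5-dihydroxycyclopentyl]-2-oxoethyl benzoate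
Product: 10 (1R,2R,3R)-2-[(benzoyloxy)acetyl]-3-(tert-butyldimethylsilyloxy)-2-hydroxycyclopentyl benzoate
Conditions: BzCl (1.1 equiv), pyridine, DMAP (cat.), CH2Cl2, 0 °C
Reagents that add atoms: benzoyl chloride, O=C(Cl)c1ccccc1
Why: Chemoselective acylation, since the secondary hydroxyl is esterified much faster than the fully substituted, flanked tertiary hydroxyl, which has to stay free for the next step.

Step 7
Reactants: 10 (1R,2R,3R)-2-[(benzoyloxy)acetyl]-3-(tert-butyldimethylsilyloxy)-2-hydroxycyclopentyl benzoate
Product: 11 [(1S,2R,5R)-5-(benzoyloxy)-2-(tert-butyldimethylsilyloxy)-1-hydroxy-6-oxocyclohexyl]methyl benzoate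
Conditions: Sc(OTf)3 (10 mol %), 2,6-di-tert-butyl-4-methylpyridine (20 mol %), 4 Å MS, toluene, 60 °C
Reagents that add atoms: none
Why: Sc(III) binds the tertiary hydroxyl and the side-chain carbonyl of 10 as a cisoid five-membered chelate, and the ring bond from the carbinol carbon to the silyloxy-bearing carbon shifts with its electron pair to the activated carbonyl carbon (suprafacial 1,2-shift, retention at the migrating carbon) while the carbinol collapses to the ring ketone C6. This is the α-ketol (acyloin) rearrangement in its ring-enlarging form, known for 1-acylcyclopentanols and as the D-homoannulation of 17-hydroxy-20-oxo steroids; it should run forward because a crowded, eclipsed cyclopentane is exchanged for a chair cyclohexanone. The six-membered ring is not closed end to end: it forms by insertion of the former side-chain carbonyl carbon (C1) into the C2–C6 bond of the five-membered ring, a one-carbon enlargement. C1, the only new stereocentre, is controlled by the chelate: with both oxygens held syn-coplanar, the carbon trans to the hydroxyl can reach only one face of the carbonyl group, so the configuration of the carbinol that is destroyed is relayed to C1 (OH trans to C2–O and cis to C5–O, CH2OBz axial). The selectivity needed is migration of CH(OTBS) rather than CH(OBz): the silyloxy carbon is the better donor, its shift swings the CH2OBz arm toward the open lower face at C5 whereas the other shift would drive that arm into the OTBS group, and only the wanted product keeps an equatorial C1–O that can stay chelated to C6=O. C2 and C5 keep their configuration, and C5–OBz is equatorial, so enolisation of the new ketone should do no harm.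

Step 8
Reactants: 11 [(1S,2R,5R)-5-(benzoyloxy)-2-(tert-butyldimethylsilyloxy)-1-hydroxy-6-oxocyclohexyl]methyl benzoate
Product: 12 [(1R,2R,5R,6S)-5-(benzoyloxy)-2-(tert-butyldimethylsilyloxy)-1,6-dihydroxycyclohexyl]methyl benzoate
Conditions: Me4NBH(OAc)3, MeCN/AcOH 1:1, −20 → 0 °C
Reagents that add atoms: none
Why: Saksena–Evans hydroxyl-directed reduction, in which hydride is delivered from the face of the C1 hydroxyl, which is also the axial trajectory opposite the axial CH2OBz arm, so C6–OH should come out equatorial and trans to both C1–OH and C5–OBz, while the acidic medium suppresses benzoyl migration.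

Step 9
Reactants: 12 [(1R,2R,5R,6S)-5-(benzoyloxy)-2-(tert-butyldimethylsilyloxy)-1,6-dihydroxycyclohexyl]methyl benzoate
Product: 13 [(1S,2R,5R,6S)-5-(benzoyloxy)-1,2,6-trihydroxycyclohexyl]methyl benzoate (target)
Conditions: HF·pyridine, pyridine/THF, 0 °C → rt
Reagents that add atoms: none
Why: Fluoride-driven desilylation under weakly acidic conditions, which frees C2–OH without the alkoxide intermediates that would move the two benzoates.

Compound list
1 | 2-bromocyclopent-2-en-1-one | O=C1CCC=C1Br | starting material
2 | (1R)-2-bromocyclopent-2-en-1-ol | BrC1=CCC[C@H]1O | intermediate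
3 | {[(1R)-2-bromocyclopent-2-en-1-yl]oxy}(tert-butyl)dimethylsilane | BrC1=CCC[C@H]1O[Si](C)(C)C(C)(C)C | intermediate
4 | 2-(benzoyloxy)acetic acid | OC(=O)COC(=O)c1ccccc1 | starting material
5 | 2-(benzoyloxy)acetyl chloride | ClC(=O)COC(=O)c1ccccc1 | intermediate
6 | [(5R)-5-(tert-butyldimethylsilyloxy)cyclopent-1-en-1-yl]lithium | [Li]C1=CCC[C@H]1O[Si](C)(C)C(C)(C)C | intermediate
7 | [(5R)-5-(tert-butyldimethylsilyloxy)cyclopent-1-en-1-yl]zinc chloride | Cl[Zn]C1=CCC[C@H]1O[Si](C)(C)C(C)(C)C | intermediate
8 | 2-[(5R)-5-(tert-butyldimethylsilyloxy)cyclopent-1-en-1-yl]-2-oxoethyl benzoate | O=C(COC(=O)c1ccccc1)C2=CCC[C@H]2O[Si](C)(C)C(C)(C)C | intermediate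
9 | 2-[(1R,2R,5R)-2-(tert-butyldimethylsilyloxy)-1,5-dihydroxycyclopentyl]-2-oxoethyl benzoate | O=C(COC(=O)c1ccccc1)[C@]2(O)[C@H](O[Si](C)(C)C(C)(C)C)CC[C@H]2O | intermediate
10 | (1R,2R,3R)-2-[(benzoyloxy)acetyl]-3-(tert-butyldimethylsilyloxy)-2-hydroxycyclopentyl benzoate | O=C(COC(=O)c1ccccc1)[C@]2(O)[C@H](O[Si](C)(C)C(C)(C)C)CC[C@H]2OC(=O)c3ccccc3 | intermediate
11 | [(1S,2R,5R)-5-(benzoyloxy)-2-(tert-butyldimethylsilyloxy)-1-hydroxy-6-oxocyclohexyl]methyl benzoate | O=C(OC[C@]1(O)[C@H](O[Si](C)(C)C(C)(C)C)CC[C@@H](OC(=O)c2ccccc2)C1=O)c1ccccc1 | intermediate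
12 | [(1R,2R,5R,6S)-5-(benzoyloxy)-2-(tert-butyldimethylsilyloxy)-1,6-dihydroxycyclohexyl]methyl benzoate | O=C(OC[C@]1(O)[C@H](O[Si](C)(C)C(C)(C)C)CC[C@@H](OC(=O)c2ccccc2)[C@@H]1O)c1ccccc1 | intermediate
13 | [(1S,2R,5R,6S)-5-(benzoyloxy)-1,2,6-trihydroxycyclohexyl]methyl benzoate | O=C(OC[C@]1(O)[C@H](O)CC[C@@H](OC(=O)c2ccccc2)[C@@H]1O)c1ccccc1 | target

Total step count: 9. Longest linear sequence: 8 (steps 1, 2, 4, 5, 6, 7, 8, 9).

Steps most likely to fail

Step 7. Two processes could compete with the wanted shift: transfer of the benzoyl group from the C5 oxygen to the cis tertiary hydroxyl, which blocks the rearrangement, and migration of the benzoyloxy-bearing carbon instead of the silyloxy-bearing one. The fallback brings in the C5 oxygen only after the ring enlargement.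
- It sets out from 8. A manganese-catalysed reductive α-hydroxylation (Mukaiyama-type hydration: Mn(dpm)3 cat., PhSiH3, O2, i-PrOH, then P(OEt)3) should trap the α-keto radical with oxygen anti to OTBS and give 2-[(1R,2R)-2-(tert-butyldimethylsilyloxy)-1-hydroxycyclopentyl]-2-oxoethyl benzoate F1.
- F1 has no ester next to the tertiary hydroxyl, and the only competitor of the secondary, oxygen-bearing carbon is a plain CH2.
- The same chelate-controlled α-ketol rearrangement should then give [(1S,2R)-2-(tert-butyldimethylsilyloxy)-1-hydroxy-6-oxocyclohexyl]methyl benzoate F2.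
- α-Benzoyloxylation at C5, the only enolisable position, with N-methyl-O-benzoylhydroxylamine hydrochloride (DMSO, rt) and equilibration to the equatorial ester comes back to the route at 11.

Step 4. The hindered alkenylzinc may transmetalate slowly, so that the α-acyloxy acid chloride is lost by decarbonylation at palladium or by ketene formation. The fallback replaces the cross-coupling by carbonyl addition and oxidation.
- It sets out from 6, which is added at −78 °C to commercial 2-oxoethyl benzoate and quenched cold with NH4Cl.
- This should give 2-[(5R)-5-(tert-butyldimethylsilyloxy)cyclopent-1-en-1-yl]-2-hydroxyethyl benzoate F3. It is a mixture of epimers at the new carbinol, which is of no consequence.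
- Dess–Martin oxidation of F3 comes back to the route at 8.

Step 8. Ligand exchange at the hindered tertiary hydroxyl may be too slow for internal hydride delivery, which would erode the facial selectivity at C6. The fallback gives up substrate direction and sets C6 by catalyst control. This is a Noyori–Ikariya asymmetric transfer hydrogenation (RuCl(p-cymene)(TsDPEN), HCO2H/Et3N, CH2Cl2), using the catalyst enantiomer that adds hydride to the face syn to C1–OH. It sets out from 11 and comes back at 12 and makes no new compound (F0).

Further compounds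
F1 | step 7 | 2-[(1R,2R)-2-(tert-butyldimethylsilyloxy)-1-hydroxycyclopentyl]-2-oxoethyl benzoate | O=C(COC(=O)c1ccccc1)[C@]2(O)[C@H](O[Si](C)(C)C(C)(C)C)CCC2
F2 | step 7 | [(1S,2R)-2-(tert-butyldimethylsilyloxy)-1-hydroxy-6-oxocyclohexyl]methyl benzoate | O=C(OC[C@]1(O)[C@H](O[Si](C)(C)C(C)(C)C)CCCC1=O)c1ccccc1
F3 | step 4 | 2-[(5R)-5-(tert-butyldimethylsilyloxy)cyclopent-1-en-1-yl]-2-hydroxyethyl benzoate | OC(COC(=O)c1ccccc1)C2=CCC[C@H]2O[Si](C)(C)C(C)(C)C
F0 | step 8 | none | none
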